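You read this flask at 20 min, and the free base charged at the start has to bring the electrophile to the part asked for by then.

electrophile 20 mM; nucleophile 21.0 mM; protic impurity 10.0 mM; time 20 min

    acid set free + free base ⇌ salt of the base (K1 = 1590 M⁻¹, k1 = 21.9 M⁻¹ s⁻¹)
    crystals ⇌ target, rate k2*(cs2 - [target]) while solid is left; crystals form when [target] > cs2 (cs2 = 7.9 mM, k2 = 2.20 s⁻¹)
    protic impurity + free base → quenched reagent (k3 = 1.31 M⁻¹ s⁻¹)
    nucleophile + acid set free ⇌ protonated nucleophile, settled at all times (K4 = 3.8 × 10⁵ M⁻¹)
    electrophile + nucleophile → acid set free + target (k5 = 8.41 M⁻¹ s⁻¹)

- the concentration of free base at which the part of the electrophile that has reacted at 20 min is just 70%, in mM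

- for target the crystals are counted in
- as a solid, counted per litre of solution: crystals
- the amount of free base is what is sought; it is there from the start
- run time (flask): 20 min

Run it slowly in your head. In the first instants the electrophile meets the full nucleophile charge, and with the concentrations as charged its half-life is 0.065 min. That is a starting figure and not the time the electrophile takes to halve, since the nucleophile falls as soon as the reaction runs. Each electrophile that reacts sets one acid free, and the nucleophile binds that acid with 3.8 × 10⁵ M⁻¹ against 1590 M⁻¹ for the free base, a far stronger hold. So each reaction costs two nucleophiles, one turned into target and one protonated, and by itself c(nucleophile) carries 10.5 mM of electrophile through.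

The middle is a balance on the nucleophile. The part asked for is 14.0 mM of electrophile, which would cost 28.0 mM of nucleophile, and the flask holds 21.0 mM. The difference is the acid excess, the acid that must stand somewhere other than on nucleophile at the wanted point: 7.00 mM.

Towards the end, my reckoning puts that excess into the salt at one free base each, and the protic impurity takes free base one for one as well. My reckoning therefore commits to 17.0 mM. With free base held at a charge of that size, the half-life of the impurity is 0.519 min, much shorter than the run, so I count the whole 10.0 mM as used. This sum leaves no free base over at the end, and my reckoning stops there.

The forecast gives 21.5 mM, higher than my sum. It works from “the near-balanced proton shuttle between protonated nucleophile and base” and keeps about 4 mM of free base at the end.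

The simulation gives 19.7 mM, within the forecast's margin, so this flask's charge stands 2.74 mM above acid excess plus impurity. The hold on this flask is the pairing of nucleophile with acid: in the run without that pairing, >99.9% of the electrophile has reacted at 20 min, against 70.0%. The acid excess also reads a second run. Take away the salt step, which does a part of the work, and the part reacted falls to 59.7%, where the excess standing as free acid is 2.87 mM.

The numbers belong to no real substance; the result is computed.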